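## Structural features

The target is a tricyclic abietane: a cyclohexane ring A, a six-membered ring B carrying the C7 ketone, and a fully substituted aromatic ring C (OH at C11 and C14, OMe at C12, isopropyl at C13) fused along C8–C9. A δ-lactone runs from the C19 carbonyl on C4 through oxygen to C20 on C10, so C4 and C10 are bridgeheads of a 2-oxabicyclo[3.3.1]nonanone with C5 as the one-carbon bridge. Three stereocentres stand side by side: quaternary C4 (methyl, C19), tertiary C5 (hydrogen trans to C20) and quaternary benzylic C10. The A/B junction is trans, C19 and C20 are cis and 1,3-diaxial on ring A, and the configuration is 4S,5R,10R. The fragile groups are the electron-rich hydroquinone (oxidised by air, fastest in base), the chelated o-hydroxyaryl ketone and, on the way, the enolisable C20 aldehyde. The real difficulty is the C9–C10 bond, which joins a quaternary carbon next to quaternary C4 to an arene with no free position left. Two further problems are the placing of six different ring C substituents and the C4/C5 relative configuration, where methyl and ester differ little in size. The key step exploits ring C itself: the C11,C14-hydroquinone with the C7 acyl group on C8 is the reduced form of a 2-acyl-1,4-benzoquinone whose only free carbon, C9, is a Michael position that an enol centred on C10 can attack to close ring B.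

## Logic of the disconnections

**25 to 23 (through 24).** The O–C19 acyl bond of the lactone is cut and C20 is taken back to the aldehyde. Both partners already sit cis and 1,3-diaxial on ring A, so ring closure needs no extra control. The gain is that C20 is available at the oxidation level whose enol is the nucleophile of the key step. The forward demand is a hydride that takes the aldehyde and spares the C7 ketone.

**23 to 21 (through 22).** The C9–C10 bond is cut. This removes ring B and the quaternary benzylic centre and leaves a monocyclic ring A joined to the arene only by the C6–C7 chain. The forward step must oxidise nothing but the hydroquinone, the enol must attack through carbon, and C9 must arrive on the α face of C10.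

**21 to 20.** Only protecting groups change: two phenol acetals and the enol ether that masks C20. The free hydroquinone and the aldehyde are too sensitive to carry through carbanion chemistry. The demand is one mild acid operation that frees all three at once.

**20 to 18 and 7.** The C7–C8 bond is cut, which makes the route convergent. The arene enters as a nucleophile whose reacting carbon is fixed by a bromine. An electrophilic acylation of the free hydroquinone nucleus would have to choose between C8 and C9, and it needs a Lewis acid that an enol ether does not survive. The demand is an acyl donor that stops at the ketone and a carbanion that leaves the hindered ester and the enol ether alone.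

**7 to 6.** The C10=C20 bond is cut, a one-carbon homologation of the ring ketone. The demand is an ylide that reacts with the ketone in the presence of ester and amide.

**6 to 3 and 4.** The C5–C6 bond is cut. The enolate must be the C5/C10 regioisomer, which only the conjugate-addition product provides, and the electrophile must enter cis to the ester.

**3 to 1.** The C4–CH3 bond is cut. The demand is an enantioselective methyl transfer to the carbon β to the ketone, with the enolate kept in a storable form.

**18 to 17, 15 and 12.** The two hydroquinone oxygens and their protecting groups are removed stepwise back to a symmetric dibromide. In 12 the two bromine positions are equivalent, so converting one of them to oxygen fixes the whole substitution pattern without any regiochemical choice. The demand is a clean single bromine–lithium exchange and an oxidation that frees the oxygen next to the remaining bromine.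

**12 to 11, 10 and 8.** The bromines and the isopropyl group are removed. Every position attacked is dictated by the two methoxy groups of a symmetric ring.

## Other disconnections considered

**Alternative 1:** The cut takes out C5–C10 and C3–C4 together, so ring A, ring B and the lactone all disappear. What remains is the benzo-fused ten-membered lactone A1 with a (Z)-enoate (C4=C5) and a 1,3-diene (C10=C1–C2=C3). Forward, heating A1 should bring about the Diels–Alder addition across the ring to give the cycloadduct A2.
- In its favour: two C–C bonds, three rings and all three stereocentres arise in one reagent-free step. The cis relation of C19 and C6 is written into the alkene geometry, which is a more secure way to set C4 against C5 than the enolate alkylation of the chosen plan. On this point the alternative is the better.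
- Against it here: both new bonds end at quaternary carbons (a trisubstituted dienophile meets a fully substituted diene terminus). The facial sense must be relayed from the single C7 silyloxy centre through a flexible medium ring. A1 itself is a long synthesis.
- After A2: the C1–C2 alkene must be hydrogenated, C7 deprotected and oxidised, and two of three aryl methyl ethers removed selectively, which means an oxidation to the quinone level and a reduction.
- Comparison: in bond count per step the cycloaddition is superior; over the whole route it is not. Mechanistically a thermal pericyclic step is at least as clean as the anodic cascade. Structurally the chosen plan uses the oxidation level of ring C productively, whereas this one must protect it and unmask it again.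

**Alternative 2:** The cut is C4–C5, which opens ring A and the lactone to the spiro-fused eight-membered unsaturated lactone enone A3. Forward, base should form the lactone dienolate, and its C4 should add across the ring to C5 of the enone to give A4.
- In its favour: the hindered C4–C5 bond forms intramolecularly, the C7 ketone and the lactone are already present, and C4 and C5 are set by the geometry of a transannular transition state from the single centre C10. For the C4/C5 relation this is again more reliable than an intermolecular alkylation, and it closes two rings where the chosen key step closes one.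
- Against it here: A3 needs a quaternary spiro centre made enantioselectively and a medium-ring lactone. The dienolate may react at the γ-carbon, and the addition is reversible. A4 still needs hydrogenation of the C2–C3 alkene and selective removal of two methyl ethers.
- Comparison: both plans rest on a Michael addition. In the chosen plan the acceptor is ring C one oxidation level up, so no phenol protection is required and the product is two steps from the target. Total step count should favour the chosen plan.

**Alternative 3:** The cut removes ring C altogether (C11–C12, C13–C14, C8–C14). Forward, the alkenyl(methoxy)carbene complex of zerovalent chromium A5 should combine with 3-methylbut-1-yne A6 and one CO ligand to give the phenol A7.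
- In its favour: a benzannulation places the bulky alkyne substituent next to the new phenol reliably, so the C13/C14 relation is secure. All three stereocentres can be finished in a bicyclic lactone before the arene exists. In arene regiocontrol it is the equal of the chosen plan.
- Against it here: chromium is stoichiometric. A7 has no oxygen at C12, carries its methyl on O11 instead of O12, and has a methylene at C7. Benzylic oxidation, oxidation of ring C, introduction of the C12 methoxy group and a reduction must follow. A5 itself requires the bicyclic lactone with an alkenyl handle at C9.
- Comparison: this is the most convergent in skeleton but the least matched in oxidation pattern. The chosen plan brings ring C in with every heteroatom in place.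

Key step: step 12

**Remarks on the chemistry**

- Assumption: atoms are named by abietane numbering (C1–C20); the seco-hydroquinone 21 is used as the mixture of its two C10 epimers, because this centre is erased in the enol of the key step.
- Assumption: the sense of the copper-catalysed methyl addition follows from the ligand enantiomer, and the one leading to 4S is used.
- Correction adopted: in acylquinone 22 the free carbon C9 is β to the C14 carbonyl and to the C7 acyl carbonyl and α to C11. Its activation is therefore assigned to C14=O and C7=O.
- Design changes to reach the precursor safely: the arene is attached as a regiodefined aryllithium and not by Lewis-acid acylation of the free hydroquinone; the C7 acyl donor is a morpholine amide from 4-(bromoacetyl)morpholine; no amine catalyst is used in the key step, because secondary amines add to acylquinones.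

## Route

Step 1
Reactants: 1 methyl 3-oxocyclohex-1-ene-1-carboxylate
Product: 3 methyl (S)-1-methyl-3-(trimethylsilyloxy)cyclohex-2-ene-1-carboxylate, via zinc enolate 2 (not isolated)
Conditions: Me2Zn (3 equiv), Cu(OTf)2 (5 mol %), chiral sulfonate-bridged NHC ligand (from its imidazolinium salt, 6 mol %), t-BuOMe, −30 °C; then TMSOTf, −30 → 0 °C
Reagents that add atoms: dimethylzinc C[Zn]C; trimethylsilyl trifluoromethanesulfonate C[Si](C)(C)OS(=O)(=O)C(F)(F)F
Why: Copper-catalysed asymmetric conjugate addition of a dialkylzinc to a β-ester-substituted cyclic enone: methyl goes to C4, the carbon β to the ketone (the stronger acceptor), and the face is chosen by the chiral NHC–copper catalyst; O-silylation of the zinc enolate stores the C5=C10 enolate regiochemistry that direct deprotonation of the ketone could not provide.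

Step 2
Reactants: 3 methyl (S)-1-methyl-3-(trimethylsilyloxy)cyclohex-2-ene-1-carboxylate; 4 4-(bromoacetyl)morpholine
Product: 6 methyl (1S,2S)-1-methyl-2-[2-(morpholin-4-yl)-2-oxoethyl]-3-oxocyclohexane-1-carboxylate, via ammonium enolate 5 (not isolated)
Conditions: Bu4N[Ph3SiF2] (1.1 equiv), THF, −78 → 0 °C
Reagents that add atoms: none
Why: Fluoride-triggered regiospecific alkylation of a silyl enol ether: desilylation gives the C5/C10 enolate, which is alkylated at C5 by the α-bromo amide (SN2); the electrophile should enter anti to the C4 methyl group (the better σ-donor and the larger group, with the ester near the enolate plane), placing the side chain cis to the ester. C5 remains epimerisable next to the ketone, and the same isomer (ester axial, side chain equatorial) is also the expected thermodynamic one.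

Step 3
Reactants: 6 methyl (1S,2S)-1-methyl-2-[2-(morpholin-4-yl)-2-oxoethyl]-3-oxocyclohexane-1-carboxylate
Product: 7 methyl (1S,2R)-3-(methoxymethylidene)-1-methyl-2-[2-(morpholin-4-yl)-2-oxoethyl]cyclohexane-1-carboxylate
Conditions: Ph3P(CH2OMe)Cl, KN(SiMe3)2, THF, 0 °C → rt
Reagents that add atoms: (methoxymethyl)triphenylphosphonium chloride COC[P+](c1ccccc1)(c1ccccc1)c1ccccc1.[Cl-]
Why: Wittig olefination with the methoxymethylene ylide turns the C10 ketone into the enol ether that carries C20 at the aldehyde oxidation level; ester and tertiary amide do not react with the ylide, the E/Z mixture is irrelevant because both isomers give the same aldehyde, and C5 ceases to be epimerisable (its descriptor changes only through the priority rules).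

Step 4
Reactants: 8 1,3-dimethoxybenzene
Product: 10 2-(2,6-dimethoxyphenyl)propan-2-ol, via 2,6-dimethoxyphenyllithium 9 (not isolated)
Conditions: n-BuLi, THF, 0 °C → rt; acetone, −78 °C → rt; aq. NH4Cl
Reagents that add atoms: acetone CC(C)=O
Why: Directed ortho-metalation: the proton between the two methoxy groups is removed selectively and the aryllithium adds to acetone (carbonyl addition).

Step 5
Reactants: 10 2-(2,6-dimethoxyphenyl)propan-2-ol
Product: 11 2-isopropyl-1,3-dimethoxybenzene
Conditions: Et3SiH, CF3CO2H, CH2Cl2, 0 °C → rt
Reagents that add atoms: none
Why: Ionic hydrogenation: acid ionises the tertiary benzylic alcohol to a cation stabilised by two ortho methoxy groups, which is reduced by hydride transfer from the silane.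

Step 6
Reactants: 11 2-isopropyl-1,3-dimethoxybenzene
Product: 12 1,5-dibromo-3-isopropyl-2,4-dimethoxybenzene
Conditions: NBS (2.1 equiv), MeCN, 0 °C → rt
Reagents that add atoms: N-bromosuccinimide O=C1CCC(=O)N1Br
Why: Electrophilic aromatic bromination: the two equivalent positions ortho to one methoxy group and para to the other are attacked, the third free position is meta to both; the product is symmetric, so no regiochemical question arises.

Step 7
Reactants: 12 1,5-dibromo-3-isopropyl-2,4-dimethoxybenzene
Product: 15 5-bromo-3-isopropyl-2,4-dimethoxyphenol, via aryllithium 13 (not isolated), via dimethyl arylboronate 14 (not isolated)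
Conditions: n-BuLi (1.0 equiv), THF, −78 °C; B(OMe)3, −78 °C → rt; then H2O2, aq. NaOH, 0 °C → rt
Reagents that add atoms: hydrogen peroxide OO
Why: Bromine–lithium exchange on one of two equivalent bromines (a second exchange on the aryllithium is much slower), borylation and oxidative C–B to C–O migration; the symmetry of 12 guarantees that the new hydroxyl (future O11) and the remaining bromine (future C8) are meta to each other with the correct neighbours.

Step 8
Reactants: 15 5-bromo-3-isopropyl-2,4-dimethoxyphenol
Product: 17 5-bromo-3-isopropyl-2-methoxybenzene-1,4-diol, via bromoquinone 16 (not isolated)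
Conditions: PhI(OAc)2, MeCN/H2O, 0 °C; then aq. Na2S2O4, EtOAc, rt
Reagents that add atoms: water O
Why: Hypervalent-iodine oxidation of a 4-methoxyphenol: water adds at the methoxy-bearing para carbon and methanol is lost (oxidative demethylation to the 1,4-quinone), which frees exactly the oxygen next to the bromine; dithionite reduction then gives the hydroquinone.

Step 9
Reactants: 17 5-bromo-3-isopropyl-2-methoxybenzene-1,4-diol
Product: 18 1-bromo-3-isopropyl-4-methoxy-2,5-bis(methoxymethoxy)benzene
Conditions: NaH, MOMCl, DMF, 0 °C → rt, argon
Reagents that add atoms: chloromethyl methyl ether COCCl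
Why: Williamson-type O-alkylation of both phenoxides; the two acetal protecting groups tolerate organolithium chemistry and fall together with the enol ether in acid.

Step 10
Reactants: 18 1-bromo-3-isopropyl-4-methoxy-2,5-bis(methoxymethoxy)benzene; 7 methyl (1S,2R)-3-(methoxymethylidene)-1-methyl-2-[2-(morpholin-4-yl)-2-oxoethyl]cyclohexane-1-carboxylate
Product: 20 methyl (1S,2R)-2-{2-[3-isopropyl-4-methoxy-2,5-bis(methoxymethoxy)phenyl]-2-oxoethyl}-3-(methoxymethylidene)-1-methylcyclohexane-1-carboxylate, via aryllithium 19 (not isolated)
Conditions: 18, n-BuLi, THF, −78 °C; then 7, −78 → −20 °C; aq. NH4Cl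
Reagents that add atoms: none
Why: Bromine–lithium exchange followed by acylation of the aryllithium with a morpholine amide (a known ketone synthesis: the tetrahedral adduct survives until work-up, so no second addition occurs); the bromine fixes the new bond at C8 without any regiochemical choice, and the hindered tertiary ester and the enol ether are not attacked at low temperature.

Step 11
Reactants: 20 methyl (1S,2R)-2-{2-[3-isopropyl-4-methoxy-2,5-bis(methoxymethoxy)phenyl]-2-oxoethyl}-3-(methoxymethylidene)-1-methylcyclohexane-1-carboxylate
Product: 21 methyl (1S,2R,3RS)-2-[2-(2,5-dihydroxy-3-isopropyl-4-methoxyphenyl)-2-oxoethyl]-3-formyl-1-methylcyclohexane-1-carboxylate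
Conditions: 2 M HCl, THF, 45 °C, degassed, argon
Reagents that add atoms: water O
Why: Aqueous acid hydrolysis of the enol ether to the C20 aldehyde and of both methoxymethyl acetals in one operation; C10 becomes a stereocentre without control, which is of no consequence since it is erased in the next step, and air is excluded because the free hydroquinone is oxidisable.

Step 12
Reactants: 21 methyl (1S,2R,3RS)-2-[2-(2,5-dihydroxy-3-isopropyl-4-methoxyphenyl)-2-oxoethyl]-3-formyl-1-methylcyclohexane-1-carboxylate
Product: 23 methyl 11,14-dihydroxy-12-methoxy-7,20-dioxoabieta-8,11,13-trien-19-oate, via acylquinone 22 (not isolated)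
Conditions: undivided cell, graphite-felt anode, Pt cathode, LiClO4 (0.1 M), MeCN/AcOH 9:1, +0.6 V vs Ag/AgCl, ca. 2.2 F/mol, rt, argon; work-up with aq. Na2S2O4
Reagents that add atoms: none
Why: Proposed new method: the anode removes two electrons and two protons from the hydroquinone ring of 21 at a potential that leaves aldehyde, ketone and ester untouched and gives acylquinone 22, in which C9 is the β-carbon of both the C14 carbonyl and the C7 acyl carbonyl and therefore a doubly activated Michael position; acid-catalysed enolisation of the α-branched aldehyde gives the C10=C20 enol common to both C10 epimers, C10 adds to C9, and loss of the C9 proton restores the aromatic hydroquinone of 23. The closest known reaction types are the anodic oxidation of catechols and hydroquinones with in situ Michael addition of 1,3-dicarbonyl nucleophiles and the amine-catalysed α-arylation of aldehydes by quinones; what is new is the intramolecular use of a simple aldehyde enol to make a quaternary benzylic carbon. Ring B closes as a six-membered ring in a 6-endo-trig mode with respect to the C8=C9 acceptor bond (6-exo with respect to the enol); attack through the enol oxygen would need an eight-membered ring. The new stereocentre C10 is controlled by the ring A chair with the C19 ester axial and the C5 side chain equatorial: the tethered C9 can reach C10 only along the equatorial α trajectory, the β face being screened by the 1,3-diaxial ester, so ring B becomes trans-fused and the formyl group ends up axial and cis to C19. Regioselectivity needs no control because C9 is the only unsubstituted quinone carbon, and chemoselectivity rests on the low oxidation potential of the hydroquinone. Over-oxidation of 23 to its quinone is harmless, since that quinone has no free position and is returned by Na2S2O4.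

Step 13
Reactants: 23 methyl 11,14-dihydroxy-12-methoxy-7,20-dioxoabieta-8,11,13-trien-19-oate
Product: 25 11,14-dihydroxy-12-methoxy-7-oxoabieta-8,11,13-trien-19,20-olide (CNP0159814.2), via hydroxy ester 24 (not isolated)
Conditions: NaBH4, THF/MeOH, −20 → 0 °C, argon; then TsOH·H2O, rt
Reagents that add atoms: none
Why: Chemoselective borohydride reduction: the aldehyde (or its O11 lactol through the open form) is reduced while the C7 ketone is deactivated as a chelated vinylogous acid or its phenoxide; the new axial hydroxymethyl group lies 1,3-diaxial to the C19 ester and closes the δ-lactone by acid-catalysed transesterification with loss of methanol; no stereocentre is formed.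

## Compound list

1 | methyl 3-oxocyclohex-1-ene-1-carboxylate | COC(=O)C1=CC(=O)CCC1 | starting material
2 | methylzinc enolate (C5=C10) of methyl (S)-1-methyl-3-oxocyclohexane-1-carboxylate | COC(=O)[C@@]1(C)CCCC(O[Zn]C)=C1 | intermediate
3 | methyl (S)-1-methyl-3-(trimethylsilyloxy)cyclohex-2-ene-1-carboxylate | COC(=O)[C@@]1(C)CCCC(O[Si](C)(C)C)=C1 | intermediate
4 | 4-(bromoacetyl)morpholine | O=C(CBr)N1CCOCC1 | starting material
5 | tetrabutylammonium enolate (C5=C10) of methyl (S)-1-methyl-3-oxocyclohexane-1-carboxylate | COC(=O)[C@@]1(C)CCCC([O-])=C1.CCCC[N+](CCCC)(CCCC)CCCC | intermediate
6 | methyl (1S,2S)-1-methyl-2-[2-(morpholin-4-yl)-2-oxoethyl]-3-oxocyclohexane-1-carboxylate | O=C(N2CCOCC2)C[C@@H]1C(=O)CCC[C@]1(C)C(=O)OC | intermediate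
7 | methyl (1S,2R)-3-(methoxymethylidene)-1-methyl-2-[2-(morpholin-4-yl)-2-oxoethyl]cyclohexane-1-carboxylate (E/Z mixture) | O=C(N2CCOCC2)C[C@@H]1C(=COC)CCC[C@]1(C)C(=O)OC | intermediate
8 | 1,3-dimethoxybenzene | COc1cccc(OC)c1 | starting material
9 | 2,6-dimethoxyphenyllithium | COc1cccc(OC)c1[Li] | intermediate
10 | 2-(2,6-dimethoxyphenyl)propan-2-ol | COc1cccc(OC)c1C(C)(C)O | intermediate
11 | 2-isopropyl-1,3-dimethoxybenzene | COc1cccc(OC)c1C(C)C | intermediate
12 | 1,5-dibromo-3-isopropyl-2,4-dimethoxybenzene | COc1c(Br)cc(Br)c(OC)c1C(C)C | intermediate
13 | (5-bromo-3-isopropyl-2,4-dimethoxyphenyl)lithium | COc1c([Li])cc(Br)c(OC)c1C(C)C | intermediate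
14 | dimethyl (5-bromo-3-isopropyl-2,4-dimethoxyphenyl)boronate | COB(OC)c1cc(Br)c(OC)c(C(C)C)c1OC | intermediate
15 | 5-bromo-3-isopropyl-2,4-dimethoxyphenol | COc1c(O)cc(Br)c(OC)c1C(C)C | intermediate
16 | 5-bromo-3-isopropyl-2-methoxycyclohexa-2,5-diene-1,4-dione | COC1=C(C(C)C)C(=O)C(Br)=CC1=O | intermediate
17 | 5-bromo-3-isopropyl-2-methoxybenzene-1,4-diol | COc1c(O)cc(Br)c(O)c1C(C)C | intermediate
18 | 1-bromo-3-isopropyl-4-methoxy-2,5-bis(methoxymethoxy)benzene | COCOc1cc(Br)c(OCOC)c(C(C)C)c1OC | intermediate
19 | [3-isopropyl-4-methoxy-2,5-bis(methoxymethoxy)phenyl]lithium | COCOc1cc([Li])c(OCOC)c(C(C)C)c1OC | intermediate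
20 | methyl (1S,2R)-2-{2-[3-isopropyl-4-methoxy-2,5-bis(methoxymethoxy)phenyl]-2-oxoethyl}-3-(methoxymethylidene)-1-methylcyclohexane-1-carboxylate | COCOc1cc(c(OCOC)c(C(C)C)c1OC)C(=O)C[C@@H]1C(=COC)CCC[C@]1(C)C(=O)OC | intermediate
21 | methyl (1S,2R,3RS)-2-[2-(2,5-dihydroxy-3-isopropyl-4-methoxyphenyl)-2-oxoethyl]-3-formyl-1-methylcyclohexane-1-carboxylate (seco-ring-B acylhydroquinone aldehyde, both C10 epimers) | COc1c(O)cc(c(O)c1C(C)C)C(=O)C[C@@H]1C(C=O)CCC[C@]1(C)C(=O)OC | intermediate
22 | methyl (1S,2R,3RS)-3-formyl-2-[2-(5-isopropyl-4-methoxy-3,6-dioxocyclohexa-1,4-dien-1-yl)-2-oxoethyl]-1-methylcyclohexane-1-carboxylate (acylquinone) | COC1=C(C(C)C)C(=O)C(=CC1=O)C(=O)C[C@@H]1C(C=O)CCC[C@]1(C)C(=O)OC | intermediate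
23 | methyl 11,14-dihydroxy-12-methoxy-7,20-dioxoabieta-8,11,13-trien-19-oate (4S,5R,10R) | COc1c(O)c2c(c(O)c1C(C)C)C(=O)C[C@@H]1[C@]2(C=O)CCC[C@]1(C)C(=O)OC | intermediate
24 | methyl 11,14,20-trihydroxy-12-methoxy-7-oxoabieta-8,11,13-trien-19-oate | COc1c(O)c2c(c(O)c1C(C)C)C(=O)C[C@@H]1[C@]2(CO)CCC[C@]1(C)C(=O)OC | intermediate
25 | 11,14-dihydroxy-12-methoxy-7-oxoabieta-8,11,13-trien-19,20-olide (4S,5R,10R; CNP0159814.2) | COc1c(O)c2c(c(O)c1C(C)C)C(=O)C[C@@H]1[C@]23CCC[C@]1(C)C(=O)OC3 | target

## Step count and least certain steps

Total step count: 13 steps. Longest linear sequence: 10 steps (8 to 25 through steps 4–13); the ring A branch is steps 1–3 and joins at step 10.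

**Step 12 (key step, Proposed new method).** The carbon–carbon bond formation at a quaternary centre may be slower than the decay of the acylquinone. The likely decay paths are internal redox isomerisation through the C6 enol of the acyl group and addition of adventitious nucleophiles at C9, because the concentration of the aldehyde enol is low. Fallback with known chemistry, setting out from 21: the two tasks are separated. Ag2O (Et2O, MgSO4) is the established oxidation of acylhydroquinones and would give acylquinone 22, this time isolated. Ring closure would then follow under enamine catalysis with a hindered primary amine salt, the known amine-catalysed α-arylation of aldehydes by quinones, and the route is rejoined at 23. This fallback makes no compound outside the list (F0).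

**Step 2.** Facial discrimination at C5 may be poor, because methyl and ester on C4 differ little in size, and the thermodynamic preference is also modest. Fallback from 3: the face is chosen by a catalyst. Tris(dibenzylideneacetone)dipalladium, Pd2(dba)3, with a chiral diphosphine ligand, allyl methyl carbonate and Bu4N[Ph3SiF2] (asymmetric Tsuji–Trost allylation of the silyl enol ether, matched ligand enantiomer) should give methyl (1S,2S)-1-methyl-3-oxo-2-(prop-2-en-1-yl)cyclohexane-1-carboxylate F1. Cleavage of the terminal alkene with catalytic RuCl3 and NaIO4 should give 2-[(1S,2S)-2-(methoxycarbonyl)-2-methyl-6-oxocyclohexyl]acetic acid F2. Carbodiimide coupling with morpholine rejoins the route at 6.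

**Step 10.** The aryllithium may deprotonate the amide at C6 instead of adding, or exchange may be incomplete at the flanked bromine; either leads to loss of the valuable amide. Fallback from 7: the amide is first reduced with Cp2Zr(H)Cl, which takes tertiary amides to aldehydes in the presence of esters, giving methyl (1S,2R)-3-(methoxymethylidene)-1-methyl-2-(2-oxoethyl)cyclohexane-1-carboxylate F3. Addition of 19 to this far more electrophilic aldehyde should give methyl (1S,2R)-2-{2-hydroxy-2-[3-isopropyl-4-methoxy-2,5-bis(methoxymethoxy)phenyl]ethyl}-3-(methoxymethylidene)-1-methylcyclohexane-1-carboxylate F4. Oxidation of the benzylic alcohol with a periodinane buffered by NaHCO3 rejoins the route at 20.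

**Step 3.** The ketone is flanked by a tertiary and a quaternary carbon, so olefination may be slow and enolisation by the basic ylide may compete, with loss of material or drift at C5. Fallback from 6: a two-stage Horner–Wittig sequence. Lithiated (methoxymethyl)diphenylphosphine oxide (LiN(iPr)2, THF, −78 °C), a smaller and more nucleophilic carbanion, should add to the ketone to give the isolable adduct methyl (1S,2S)-3-[(diphenylphosphoryl)(methoxy)methyl]-3-hydroxy-1-methyl-2-[2-(morpholin-4-yl)-2-oxoethyl]cyclohexane-1-carboxylate F5. Elimination with NaH in THF rejoins the route at 7.

## Further compounds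

F0 | step 12 | none | none
F1 | step 2 | methyl (1S,2S)-1-methyl-3-oxo-2-(prop-2-en-1-yl)cyclohexane-1-carboxylate | C=CC[C@@H]1C(=O)CCC[C@]1(C)C(=O)OC
F2 | step 2 | 2-[(1S,2S)-2-(methoxycarbonyl)-2-methyl-6-oxocyclohexyl]acetic acid | OC(=O)C[C@@H]1C(=O)CCC[C@]1(C)C(=O)OC
F3 | step 10 | methyl (1S,2R)-3-(methoxymethylidene)-1-methyl-2-(2-oxoethyl)cyclohexane-1-carboxylate | O=CC[C@@H]1C(=COC)CCC[C@]1(C)C(=O)OC
F4 | step 10 | methyl (1S,2R)-2-{2-hydroxy-2-[3-isopropyl-4-methoxy-2,5-bis(methoxymethoxy)phenyl]ethyl}-3-(methoxymethylidene)-1-methylcyclohexane-1-carboxylate (both carbinol epimers) | COCOc1cc(c(OCOC)c(C(C)C)c1OC)C(O)C[C@@H]1C(=COC)CCC[C@]1(C)C(=O)OC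
F5 | step 3 | methyl (1S,2S)-3-[(diphenylphosphoryl)(methoxy)methyl]-3-hydroxy-1-methyl-2-[2-(morpholin-4-yl)-2-oxoethyl]cyclohexane-1-carboxylate (diastereomer mixture at the two new centres) | O=C(N2CCOCC2)C[C@@H]1C(O)(C(OC)P(=O)(c3ccccc3)c3ccccc3)CCC[C@]1(C)C(=O)OC
A1 | alternative 1 | benzo-fused ten-membered lactone with (Z)-enoate, C7 silyl ether and C10 butadienyl unit (seco precursor of the cycloaddition) | COc1c(OC)c2c(c(OC)c1C(C)C)[C@H](O[Si](C)(C)C(C)(C)C)C/C=C(C)\C(=O)OCC2=CC=C
A2 | alternative 1 | 7-(tert-butyldimethylsilyloxy)-11,12,14-trimethoxyabieta-1,8,11,13-tetraen-19,20-olide | COc1c(OC)c2c(c(OC)c1C(C)C)[C@H](O[Si](C)(C)C(C)(C)C)C[C@@H]1[C@]23C=CC[C@]1(C)C(=O)OC3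
A3 | alternative 2 | spiro-fused naphthalenone enone with eight-membered α,β-unsaturated lactone | COc1c(OC)c2c(c(OC)c1C(C)C)C(=O)C=C[C@]23CC/C=C(C)\C(=O)OC3
A4 | alternative 2 | 11,12,14-trimethoxy-7-oxoabieta-2,8,11,13-tetraen-19,20-olide | COc1c(OC)c2c(c(OC)c1C(C)C)C(=O)C[C@@H]1[C@]23CC=C[C@]1(C)C(=O)OC3
A5 | alternative 3 | pentacarbonyl[methoxy(alkenyl)carbene]chromium complex of the bicyclic lactone | COC(C1=CCC[C@@H]2[C@]13CCC[C@]2(C)C(=O)OC3)=[Cr](=C=O)(=C=O)(=C=O)(=C=O)=C=O
A6 | alternative 3 | 3-methylbut-1-yne | CC(C)C#C
A7 | alternative 3 | 14-hydroxy-11-methoxyabieta-8,11,13-trien-19,20-olide | c1c(OC)c2c(c(O)c1C(C)C)CC[C@@H]1[C@]23CCC[C@]1(C)C(=O)OC3
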